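**Assumption:** the target has no stereocentre and no hindered axis, so it is achiral; "single enantiomer" needs no stereocontrol. The SMILES is read as the linear hexamer H–[O–C6H2(OH)2]6–OH, with a 2,4,6-trihydroxyphenoxy head (ring A) and a 3,4,5-trihydroxyphenyl end (ring F).

## Retrosynthetic overview

1. Target ⇐ global hydrogenolysis of the trideca-O-benzyl hexamer (13 OBn, one free OH on ring F).
2. The only bonds between the six rings are five diaryl ether C–O bonds; there is no C–C bond outside the rings. Each ether is cut to a 2,6-bis(benzyloxy)phenoxide plus 2,6-bis(benzyloxy)-4-fluorobenzaldehyde, joined by formyl-activated addition–elimination.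
3. After each coupling the formyl group is converted to OH (Baeyer–Villiger/Dakin), which regenerates the flanked phenol for the next coupling.
4. No ring is constructed; the six benzene rings come from commercial arenes and are attached in the order A → B → C → D → E → F.
5. Ring A phenol comes from 1,3,5-tris(benzyloxy)benzene (Vilsmeier, then Dakin); the monomer comes from 4-fluoro-2,6-dimethoxybenzaldehyde (demethylation, benzylation).

**Notation:** Bn = benzyl. A = 2,4,6-tris(benzyloxy)phenyl. B, C, D, E, F = 2,6-bis(benzyloxy)-1,4-phenylene rings. Each is bound through its C-4 (flanked by two H) to the oxygen that sits between the two OBn groups of the preceding ring. Its C-1 (between its own two OBn groups) carries CHO, OCHO, OH or the oxygen to the next ring.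

## Route

Step 1
Reactants: 1 4-fluoro-2,6-dimethoxybenzaldehyde
Product: 2 4-fluoro-2,6-dihydroxybenzaldehyde
Conditions: AlCl3 (3 equiv), CH2Cl2, 0 °C → rt; then 2 M HCl
Reagents that add atoms: none
Why: Lewis-acid aryl methyl ether cleavage, assisted by chelation of aluminium between the formyl oxygen and each ortho-methoxy oxygen (chloride attacks the methyl group), leaves the C–F bond and the aldehyde intact.

Step 2
Reactants: 2 4-fluoro-2,6-dihydroxybenzaldehyde
Product: 3 2,6-bis(benzyloxy)-4-fluorobenzaldehyde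
Conditions: BnBr (2.5 equiv), K2CO3, DMF, 40 °C
Reagents that add atoms: benzyl bromide, BrCc1ccccc1
Why: Williamson etherification of both phenoxides is fast and O-selective because the formyl group suppresses C-alkylation, while the phenoxide-bearing ring is too electron-rich for competing fluoride displacement at this temperature.

Step 3
Reactants: 4 1,3,5-tris(benzyloxy)benzene
Product: 6 2,4,6-tris(benzyloxy)benzaldehyde, via aryl iminium chloride 5 (not isolated)
Conditions: POCl3 (1.5 equiv), DMF, 0 → 60 °C; then H2O, 0 °C → rt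
Reagents that add atoms: N,N-dimethylformamide, CN(C)C=O; water, O
Why: Vilsmeier–Haack formylation, in which the enol-ether-like arene adds to the chloroiminium ion in a Mannich-type C–C bond formation, can give only one product because the three ring CH positions are equivalent and the iminium group blocks a second attack.

Step 4
Reactants: 6 2,4,6-tris(benzyloxy)benzaldehyde
Product: 8 2,4,6-tris(benzyloxy)phenol, via monomer formate 7 (not isolated)
Conditions: mCPBA (1.3 equiv), CH2Cl2, 0 °C → rt; aq Na2SO3/NaHCO3 wash; then K2CO3 (0.2 equiv), MeOH/THF, rt, Ar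
Reagents that add atoms: mCPBA, O=C(OO)c1cccc(Cl)c1
Why: Baeyer–Villiger (Dakin-type) oxidation, in which the electron-rich trialkoxyaryl group migrates in preference to H, gives the aryl formate, which base-catalysed methanolysis cleaves to the phenol after the peracid has been removed.

Step 5
Reactants: 8 2,4,6-tris(benzyloxy)phenol; 3 2,6-bis(benzyloxy)-4-fluorobenzaldehyde (1.2 equiv)
Product: 9 dimer aldehyde A–O–B–CHO, 2,6-bis(benzyloxy)-4-[2,4,6-tris(benzyloxy)phenoxy]benzaldehyde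
Conditions: Cs2CO3 (1.5 equiv), degassed DMSO, 80 °C, Ar
Reagents that add atoms: none
Why: Nucleophilic aromatic substitution (addition–elimination): the flanked, electron-rich phenoxide adds para to the formyl group of 3 in a vinylogous conjugate addition and the Meisenheimer adduct expels fluoride, so the ether oxygen lands on the H-flanked carbon of ring B with no stereocentre formed.

Step 6
Reactants: 9 dimer aldehyde A–O–B–CHO
Product: 11 dimer phenol A–O–B–OH, 2,6-bis(benzyloxy)-4-[2,4,6-tris(benzyloxy)phenoxy]phenol, via dimer formate 10 (not isolated)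
Conditions: mCPBA (1.3 equiv), CH2Cl2, 0 °C → rt; aq Na2SO3/NaHCO3 wash; then K2CO3 (0.2 equiv), MeOH/THF, rt, Ar
Reagents that add atoms: mCPBA, O=C(OO)c1cccc(Cl)c1
Why: Baeyer–Villiger oxidation of the 2,6-dialkoxy-4-aryloxybenzaldehyde proceeds by aryl migration to the formate, and methanolysis then frees the new flanked phenol without touching benzyl or diaryl ethers.

Step 7
Reactants: 11 dimer phenol A–O–B–OH; 3 2,6-bis(benzyloxy)-4-fluorobenzaldehyde (1.2 equiv)
Product: 12 trimer aldehyde A–O–B–O–C–CHO, 2,6-bis(benzyloxy)-4-{2,6-bis(benzyloxy)-4-[2,4,6-tris(benzyloxy)phenoxy]phenoxy}benzaldehyde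
Conditions: Cs2CO3 (1.5 equiv), degassed DMSO, 80 °C, Ar
Reagents that add atoms: none
Why: The same formyl-activated SNAr as in step 5 applies because the nucleophilic site of 11 has the same 2,6-bis(benzyloxy)phenoxide environment as 8, and the older diaryl ethers carry no activating group and cannot exchange.

Step 8
Reactants: 12 trimer aldehyde A–O–B–O–C–CHO
Product: 14 trimer phenol A–O–B–O–C–OH, via trimer formate 13 (not isolated)
Conditions: mCPBA (1.3 equiv), CH2Cl2, 0 °C → rt; aq Na2SO3/NaHCO3 wash; then K2CO3 (0.2 equiv), MeOH/THF, rt, Ar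
Reagents that add atoms: mCPBA, O=C(OO)c1cccc(Cl)c1
Why: Baeyer–Villiger oxidation with aryl migration followed by formate methanolysis, as in step 6, is faster at 0 °C than peracid attack on the alkoxy-substituted rings.

Step 9
Reactants: 14 trimer phenol A–O–B–O–C–OH; 3 2,6-bis(benzyloxy)-4-fluorobenzaldehyde (1.2 equiv)
Product: 15 tetramer aldehyde A–O–B–O–C–O–D–CHO (nona-O-benzyl)
Conditions: Cs2CO3 (1.5 equiv), degassed DMSO/THF, 80 °C, Ar
Reagents that add atoms: none
Why: SNAr (addition–elimination) of the terminal phenoxide at the fluorine-bearing carbon para to the formyl group of 3, identical in its local electronics to step 5.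

Step 10
Reactants: 15 tetramer aldehyde A–O–B–O–C–O–D–CHO
Product: 17 tetramer phenol A–O–B–O–C–O–D–OH, via tetramer formate 16 (not isolated)
Conditions: mCPBA (1.3 equiv), CH2Cl2, 0 °C → rt; aq Na2SO3/NaHCO3 wash; then K2CO3 (0.2 equiv), MeOH/THF, rt, Ar
Reagents that add atoms: mCPBA, O=C(OO)c1cccc(Cl)c1
Why: Baeyer–Villiger oxidation of the terminal electron-rich aldehyde to the formate and mild methanolysis, as in step 6.

Step 11
Reactants: 17 tetramer phenol A–O–B–O–C–O–D–OH; 3 2,6-bis(benzyloxy)-4-fluorobenzaldehyde (1.2 equiv)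
Product: 18 pentamer aldehyde A–O–B–O–C–O–D–O–E–CHO (undeca-O-benzyl)
Conditions: Cs2CO3 (1.5 equiv), degassed DMSO/THF, 80 °C, Ar
Reagents that add atoms: none
Why: Formyl-activated SNAr of the terminal phenoxide on 3 with fluoride as the leaving group, as in step 5.

Step 12
Reactants: 18 pentamer aldehyde A–O–B–O–C–O–D–O–E–CHO
Product: 20 pentamer phenol A–O–B–O–C–O–D–O–E–OH, via pentamer formate 19 (not isolated)
Conditions: mCPBA (1.3 equiv), CH2Cl2, 0 °C → rt; aq Na2SO3/NaHCO3 wash; then K2CO3 (0.2 equiv), MeOH/THF, rt, Ar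
Reagents that add atoms: mCPBA, O=C(OO)c1cccc(Cl)c1
Why: Baeyer–Villiger oxidation with aryl migration and formate methanolysis, as in step 6.

Step 13
Reactants: 20 pentamer phenol A–O–B–O–C–O–D–O–E–OH; 3 2,6-bis(benzyloxy)-4-fluorobenzaldehyde (1.3 equiv)
Product: 21 hexamer aldehyde A–O–B–O–C–O–D–O–E–O–F–CHO (trideca-O-benzyl)
Conditions: Cs2CO3 (1.5 equiv), degassed DMSO/THF, 80 °C, Ar
Reagents that add atoms: none
Why: The last formyl-activated SNAr attaches ring F through its H-flanked carbon, by the same addition–elimination as in step 5.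

Step 14
Reactants: 21 hexamer aldehyde A–O–B–O–C–O–D–O–E–O–F–CHO
Product: 23 hexamer phenol A–O–B–O–C–O–D–O–E–O–F–OH (trideca-O-benzyl ether of the target), via hexamer formate 22 (not isolated)
Conditions: mCPBA (1.3 equiv), CH2Cl2, 0 °C → rt; aq Na2SO3/NaHCO3 wash; then K2CO3 (0.2 equiv), MeOH/THF, rt, Ar
Reagents that add atoms: mCPBA, O=C(OO)c1cccc(Cl)c1
Why: Baeyer–Villiger oxidation converts the last formyl group into the central oxygen of the 3,4,5-trioxygenated ring F, and methanolysis of the formate gives the phenol.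

Step 15
Reactants: 23 hexamer phenol (trideca-O-benzyl ether of the target)
Product: 24 target CNP0187343.0
Conditions: H2 (1 atm), 20% Pd(OH)2/C, THF/MeOH 1:1, rt; filter under Ar; Sephadex LH-20 (degassed MeOH)
Reagents that add atoms: none
Why: Catalytic hydrogenolysis cleaves all thirteen benzyl aryl ethers under neutral conditions, while diaryl ethers and the arene rings are inert, so the air-sensitive polyphenol is released without acid, base or oxidant.

## Compound list

1 | 4-fluoro-2,6-dimethoxybenzaldehyde | COc1cc(F)cc(OC)c1C=O | starting material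
2 | 4-fluoro-2,6-dihydroxybenzaldehyde | O=Cc1c(O)cc(F)cc1O | intermediate
3 | 2,6-bis(benzyloxy)-4-fluorobenzaldehyde | O=Cc1c(OCc2ccccc2)cc(F)cc1OCc1ccccc1 | intermediate
4 | 1,3,5-tris(benzyloxy)benzene | c1ccc(COc2cc(OCc3ccccc3)cc(OCc3ccccc3)c2)cc1 | starting material
5 | N,N-dimethyl-[2,4,6-tris(benzyloxy)phenyl]methaniminium chloride (aryl iminium chloride) | C[N+](C)=Cc1c(OCc2ccccc2)cc(OCc2ccccc2)cc1OCc1ccccc1.[Cl-] | intermediate
6 | 2,4,6-tris(benzyloxy)benzaldehyde | O=Cc1c(OCc2ccccc2)cc(OCc2ccccc2)cc1OCc1ccccc1 | intermediate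
7 | 2,4,6-tris(benzyloxy)phenyl formate (monomer formate) | O=COc1c(OCc2ccccc2)cc(OCc2ccccc2)cc1OCc1ccccc1 | intermediate
8 | 2,4,6-tris(benzyloxy)phenol | Oc1c(OCc2ccccc2)cc(OCc2ccccc2)cc1OCc1ccccc1 | intermediate
9 | dimer aldehyde A–O–B–CHO | O=Cc1c(OCc7ccccc7)cc(Oc2c(OCc7ccccc7)cc(OCc7ccccc7)cc2OCc7ccccc7)cc1OCc7ccccc7 | intermediate
10 | dimer formate A–O–B–OCHO | O=COc1c(OCc7ccccc7)cc(Oc2c(OCc7ccccc7)cc(OCc7ccccc7)cc2OCc7ccccc7)cc1OCc7ccccc7 | intermediate
11 | dimer phenol A–O–B–OH | Oc1c(OCc7ccccc7)cc(Oc2c(OCc7ccccc7)cc(OCc7ccccc7)cc2OCc7ccccc7)cc1OCc7ccccc7 | intermediate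
12 | trimer aldehyde A–O–B–O–C–CHO | O=Cc1c(OCc7ccccc7)cc(Oc2c(OCc7ccccc7)cc(Oc3c(OCc7ccccc7)cc(OCc7ccccc7)cc3OCc7ccccc7)cc2OCc7ccccc7)cc1OCc7ccccc7 | intermediate
13 | trimer formate A–O–B–O–C–OCHO | O=COc1c(OCc7ccccc7)cc(Oc2c(OCc7ccccc7)cc(Oc3c(OCc7ccccc7)cc(OCc7ccccc7)cc3OCc7ccccc7)cc2OCc7ccccc7)cc1OCc7ccccc7 | intermediate
14 | trimer phenol A–O–B–O–C–OH | Oc1c(OCc7ccccc7)cc(Oc2c(OCc7ccccc7)cc(Oc3c(OCc7ccccc7)cc(OCc7ccccc7)cc3OCc7ccccc7)cc2OCc7ccccc7)cc1OCc7ccccc7 | intermediate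
15 | tetramer aldehyde A–O–B–O–C–O–D–CHO | O=Cc1c(OCc7ccccc7)cc(Oc2c(OCc7ccccc7)cc(Oc3c(OCc7ccccc7)cc(Oc4c(OCc7ccccc7)cc(OCc7ccccc7)cc4OCc7ccccc7)cc3OCc7ccccc7)cc2OCc7ccccc7)cc1OCc7ccccc7 | intermediate
16 | tetramer formate A–O–B–O–C–O–D–OCHO | O=COc1c(OCc7ccccc7)cc(Oc2c(OCc7ccccc7)cc(Oc3c(OCc7ccccc7)cc(Oc4c(OCc7ccccc7)cc(OCc7ccccc7)cc4OCc7ccccc7)cc3OCc7ccccc7)cc2OCc7ccccc7)cc1OCc7ccccc7 | intermediate
17 | tetramer phenol A–O–B–O–C–O–D–OH | Oc1c(OCc7ccccc7)cc(Oc2c(OCc7ccccc7)cc(Oc3c(OCc7ccccc7)cc(Oc4c(OCc7ccccc7)cc(OCc7ccccc7)cc4OCc7ccccc7)cc3OCc7ccccc7)cc2OCc7ccccc7)cc1OCc7ccccc7 | intermediate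
18 | pentamer aldehyde A–O–B–O–C–O–D–O–E–CHO | O=Cc1c(OCc7ccccc7)cc(Oc2c(OCc7ccccc7)cc(Oc3c(OCc7ccccc7)cc(Oc4c(OCc7ccccc7)cc(Oc5c(OCc7ccccc7)cc(OCc7ccccc7)cc5OCc7ccccc7)cc4OCc7ccccc7)cc3OCc7ccccc7)cc2OCc7ccccc7)cc1OCc7ccccc7 | intermediate
19 | pentamer formate A–O–B–O–C–O–D–O–E–OCHO | O=COc1c(OCc7ccccc7)cc(Oc2c(OCc7ccccc7)cc(Oc3c(OCc7ccccc7)cc(Oc4c(OCc7ccccc7)cc(Oc5c(OCc7ccccc7)cc(OCc7ccccc7)cc5OCc7ccccc7)cc4OCc7ccccc7)cc3OCc7ccccc7)cc2OCc7ccccc7)cc1OCc7ccccc7 | intermediate
20 | pentamer phenol A–O–B–O–C–O–D–O–E–OH | Oc1c(OCc7ccccc7)cc(Oc2c(OCc7ccccc7)cc(Oc3c(OCc7ccccc7)cc(Oc4c(OCc7ccccc7)cc(Oc5c(OCc7ccccc7)cc(OCc7ccccc7)cc5OCc7ccccc7)cc4OCc7ccccc7)cc3OCc7ccccc7)cc2OCc7ccccc7)cc1OCc7ccccc7 | intermediate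
21 | hexamer aldehyde A–O–B–O–C–O–D–O–E–O–F–CHO | O=Cc1c(OCc7ccccc7)cc(Oc2c(OCc7ccccc7)cc(Oc3c(OCc7ccccc7)cc(Oc4c(OCc7ccccc7)cc(Oc5c(OCc7ccccc7)cc(Oc6c(OCc7ccccc7)cc(OCc7ccccc7)cc6OCc7ccccc7)cc5OCc7ccccc7)cc4OCc7ccccc7)cc3OCc7ccccc7)cc2OCc7ccccc7)cc1OCc7ccccc7 | intermediate
22 | hexamer formate A–O–B–O–C–O–D–O–E–O–F–OCHO | O=COc1c(OCc7ccccc7)cc(Oc2c(OCc7ccccc7)cc(Oc3c(OCc7ccccc7)cc(Oc4c(OCc7ccccc7)cc(Oc5c(OCc7ccccc7)cc(Oc6c(OCc7ccccc7)cc(OCc7ccccc7)cc6OCc7ccccc7)cc5OCc7ccccc7)cc4OCc7ccccc7)cc3OCc7ccccc7)cc2OCc7ccccc7)cc1OCc7ccccc7 | intermediate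
23 | hexamer phenol A–O–B–O–C–O–D–O–E–O–F–OH (trideca-O-benzyl ether of the target) | Oc1c(OCc7ccccc7)cc(Oc2c(OCc7ccccc7)cc(Oc3c(OCc7ccccc7)cc(Oc4c(OCc7ccccc7)cc(Oc5c(OCc7ccccc7)cc(Oc6c(OCc7ccccc7)cc(OCc7ccccc7)cc6OCc7ccccc7)cc5OCc7ccccc7)cc4OCc7ccccc7)cc3OCc7ccccc7)cc2OCc7ccccc7)cc1OCc7ccccc7 | intermediate
24 | CNP0187343.0 (achiral) | Oc1cc(O)c(Oc2cc(O)c(Oc3cc(O)c(Oc4cc(O)c(Oc5cc(O)c(Oc6cc(O)c(O)c(O)c6)c(O)c5)c(O)c4)c(O)c3)c(O)c2)c(O)c1 | target

## Step count

Total steps: 15. Longest linear sequence: 13 steps (steps 3–15 from 4; equally steps 1, 2 and 5–15 from 1).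

## Three steps most likely to fail, with fallbacks

**Step 5 (and its repeats 7, 9, 11, 13).** The electrophile carries two alkoxy groups that weaken the formyl activation, and the nucleophile is a flanked, oxidation-prone phenoxide. Fallback (sets out from 8, comes back at 9): replace the uncatalysed substitution by a copper-catalysed Ullmann ether coupling. Commercial 4-bromo-2,6-difluorobenzaldehyde is treated with benzyl alcohol and Cs2CO3 in DMF at 60 °C; both ortho-fluorides are displaced and the bromide stays. This gives 2,6-bis(benzyloxy)-4-bromobenzaldehyde F1. Phenol 8 is then coupled with it (CuI, picolinic acid, K3PO4, DMSO, 90 °C) to give 9. The same swap serves the later couplings.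

**Step 14 (the largest Baeyer–Villiger substrate; the same concern applies in a milder form to steps 6–12).** Peracid may attack one of the six alkoxy-rich rings or the liberated phenol before the formyl group is consumed. Fallback (sets out from 20, comes back at 24): avoid the sixth aldehyde and its oxidation by bringing in ring F with all three oxygens in place. 5-Bromo-1,2,3-trimethoxybenzene is demethylated with BBr3 (CH2Cl2, −78 °C → rt) to 5-bromobenzene-1,2,3-triol F2. This is benzylated (BnBr, K2CO3, DMF, Ar) to 5-bromo-1,2,3-tris(benzyloxy)benzene F3. F3 is coupled with 20 by Ullmann etherification (CuI, N,N-dimethylglycine, Cs2CO3, dioxane, 100 °C) to give the tetradeca-O-benzyl hexamer F4. Hydrogenolysis of F4 under the step 15 conditions gives 24.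

**Step 15.** Thirteen hydrogenolyses on one molecule may stall at partly benzylated stages, and the free polyphenol is air-sensitive and hard to purify. Fallback (sets out from 23, comes back at 24): debenzylate with a Lewis acid and isolate through a stable ester. Compound 23 is treated with BCl3 and pentamethylbenzene as benzyl-cation scavenger (CH2Cl2, −78 °C) and quenched with MeOH. The crude polyphenol is acetylated directly (Ac2O, pyridine, DMAP) to the tetradecaacetate F5, which can be chromatographed on silica. Deacetylation (catalytic NaOMe, degassed MeOH, 0 °C, Ar; acidic resin quench) then gives 24.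

## Further compounds

F1 | step 5 | 2,6-bis(benzyloxy)-4-bromobenzaldehyde | O=Cc1c(OCc2ccccc2)cc(Br)cc1OCc1ccccc1
F2 | step 14 | 5-bromobenzene-1,2,3-triol | Oc1cc(Br)cc(O)c1O
F3 | step 14 | 5-bromo-1,2,3-tris(benzyloxy)benzene | Brc1cc(OCc2ccccc2)c(OCc2ccccc2)c(OCc2ccccc2)c1
F4 | step 14 | tetradeca-O-benzyl hexamer (fully benzylated target) | c7ccccc7COc1c(OCc7ccccc7)cc(Oc2c(OCc7ccccc7)cc(Oc3c(OCc7ccccc7)cc(Oc4c(OCc7ccccc7)cc(Oc5c(OCc7ccccc7)cc(Oc6c(OCc7ccccc7)cc(OCc7ccccc7)cc6OCc7ccccc7)cc5OCc7ccccc7)cc4OCc7ccccc7)cc3OCc7ccccc7)cc2OCc7ccccc7)cc1OCc7ccccc7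
F5 | step 15 | tetradecaacetate of the target | CC(=O)Oc1cc(OC(C)=O)c(Oc2cc(OC(C)=O)c(Oc3cc(OC(C)=O)c(Oc4cc(OC(C)=O)c(Oc5cc(OC(C)=O)c(Oc6cc(OC(C)=O)c(OC(C)=O)c(OC(C)=O)c6)c(OC(C)=O)c5)c(OC(C)=O)c4)c(OC(C)=O)c3)c(OC(C)=O)c2)c(OC(C)=O)c1
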